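## Retrosynthetic overview

1. In the nine-membered ring B, C8 is a 1,1-disubstituted alkene carbon (C8=CH2) lying between C7H2 and the cyclobutane carbon C9. The C7–C8 bond is therefore cut last, giving a C8 enol triflate and a C7 alkylborane grown from a C5 vinyl group (intramolecular B-alkyl Suzuki–Miyaura coupling).
2. The pyran ring is cut at aryl–O to a C4 tertiary alcohol and an aryl bromide (Pd C–O coupling, C4–O bond untouched). C4 comes from chelate/Felkin-controlled MeMgBr addition to a C3–C4(=O)–C5 ketone.
3. C3–C4 comes from a cyclobutane Grignard reagent and a Weinreb amide. The amide is made by opening a temporary 5-bromodihydrocoumarin, in which C1' (Rh-catalysed asymmetric phenylation) and C5 (trans alkylation) are set.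
4. (−)-α-Pinene supplies C1 of the cyclobutane, through cleavage, Baeyer–Villiger oxidation, a cyclobutanone aldol at C9 (trans) and deoxygenation at C10.
5. Ring order: cyclobutane (chiral pool), then the temporary lactone (opened again), then the pyran ring, then ring B. The formyl groups and free phenols come last.

Key step: step 24

Assumption: atom labels follow caryophyllane numbering (C1/C9 cyclobutane CH, C4 O-bearing quaternary carbon, C5, C8 methylidene carbon, C1' = CHPh; arene positions 5–8 as in a chroman). The C8 carbinol (steps 6–20) and the C10 carbinol (steps 8–9) are carried as epimer mixtures because both centres are erased later.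

## Route

Step 1
Reactants: 1 (−)-α-pinene
Product: 2 cis-pinonic acid, 2-[(1R,3R)-3-acetyl-2,2-dimethylcyclobutyl]acetic acid
Conditions: RuCl3·xH2O (2 mol %), NaIO4, CCl4/MeCN/H2O, rt
Reagents that add atoms: sodium periodate, [Na+].[O-]I(=O)(=O)=O; water, O
Why: Ruthenium tetroxide-type oxidative cleavage of the trisubstituted alkene leaves both cyclobutane stereocentres untouched, and the pinene C5 carbon that carries CH2CO2H becomes C1 of the target.

Step 2
Reactants: 2 cis-pinonic acid
Product: 3 2-[(1R,3R)-3-acetoxy-2,2-dimethylcyclobutyl]acetic acid (cis)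
Conditions: mCPBA, CF3CO2H (1 equiv), CH2Cl2, rt, dark
Reagents that add atoms: mCPBA, OOC(=O)c1cccc(Cl)c1
Why: Baeyer–Villiger oxidation in which the secondary cyclobutyl carbon migrates in preference to methyl, with retention, turning the acetyl group into a ring C–O bond at the future C10.

Step 3
Reactants: 3 acetoxy acid
Product: 4 (1R,3S)-3-(2-hydroxyethyl)-2,2-dimethylcyclobutan-1-ol (cis)
Conditions: LiAlH4, THF, 0 °C → reflux; aq. work-up
Reagents that add atoms: none
Why: Hydride reduction converts the acid into the C2–C3 hydroxyethyl arm and cleaves the acetate in the same operation without touching a stereocentre.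

Step 4
Reactants: 4 diol
Product: 5 (1R,3R)-3-(2-chloroethyl)-2,2-dimethylcyclobutan-1-ol (cis)
Conditions: PPh3 (1.1 equiv), CCl4, CH2Cl2, 0 → 40 °C
Reagents that add atoms: tetrachloromethane, ClC(Cl)(Cl)Cl
Why: Appel chlorination should select the unhindered primary alcohol over the cyclobutanol flanked by the gem-dimethyl carbon, giving a handle that tolerates the following enolate, hydride and radical steps.

Step 5
Reactants: 5 chloro alcohol
Product: 6 (R)-3-(2-chloroethyl)-2,2-dimethylcyclobutan-1-one
Conditions: Dess–Martin periodinane, CH2Cl2, rt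
Reagents that add atoms: none
Why: Dess–Martin oxidation gives the cyclobutanone under neutral conditions, and C1 is β to the carbonyl and so cannot epimerise.

Step 6
Reactants: 6 cyclobutanone
Product: 7 (3S,4R)-3-(2-chloroethyl)-4-(1-hydroxyethyl)-2,2-dimethylcyclobutan-1-one (C1/C9 trans)
Conditions: LiN(i-Pr)2, THF, −78 °C; MeCHO, −78 °C; aq. work-up
Reagents that add atoms: acetaldehyde, CC=O
Why: Lithium enolate aldol addition in which only C9 can enolise (C11 is quaternary) and acetaldehyde should approach anti to the neighbouring C1 arm, setting C9 trans to C1, which is also the thermodynamic arrangement.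

Step 7
Reactants: 7 aldol
Product: 8 benzyl ether of 7
Conditions: BnOC(=NH)CCl3, TfOH (cat.), CH2Cl2/cyclohexane, 0 °C
Reagents that add atoms: benzyl 2,2,2-trichloroacetimidate, N=C(OCc1ccccc1)C(Cl)(Cl)Cl
Why: Acid-catalysed imidate benzylation protects the β-hydroxy ketone without the base that would trigger retro-aldol cleavage.

Step 8
Reactants: 8 benzyloxy ketone
Product: 9 C10 cyclobutanol
Conditions: NaBH4, MeOH, 0 °C
Reagents that add atoms: none
Why: Borohydride reduction of the strained ketone is fast, and the new C10 carbinol configuration is irrelevant because the oxygen is removed next.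

Step 9
Reactants: 9 cyclobutanol
Product: 10 O-cyclobutyl imidazole-1-carbothioate of 9
Conditions: 1,1'-thiocarbonyldiimidazole, DMAP (cat.), toluene, 90 °C
Reagents that add atoms: 1,1'-thiocarbonyldiimidazole, S=C(n1ccnc1)n1ccnc1
Why: Neutral thioacylation avoids an alkoxide that could displace the primary chloride intramolecularly.

Step 10
Reactants: 10 thiocarbonyl derivative
Product: 11 [(1-{(1R,2S)-2-(2-chloroethyl)-3,3-dimethylcyclobutyl}ethoxy)methyl]benzene (trans cyclobutane chloride)
Conditions: Bu3SnH, AIBN (cat.), toluene, 100 °C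
Reagents that add atoms: none
Why: Barton–McCombie deoxygenation replaces the C10 oxygen by hydrogen, the thiocarbonyl group reacting with stannyl radicals far faster than a primary alkyl chloride.

Step 11
Reactants: 12 5-bromoresorcinol; 13 ethyl propiolate
Product: 14 5-bromo-7-hydroxycoumarin
Conditions: ZnCl2, dioxane, 100 °C
Reagents that add atoms: none
Why: Pechmann-type propiolate coumarin synthesis, in which hydroarylation should occur at the ring carbon para to one hydroxyl and ortho to the other rather than at the crowded position between them, placing bromine at coumarin C5.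

Step 12
Reactants: 14 bromohydroxycoumarin
Product: 15 5-bromo-7-(methoxymethoxy)coumarin
Conditions: MOMCl, i-Pr2NEt, CH2Cl2, 0 °C → rt
Reagents that add atoms: chloromethyl methyl ether, COCCl
Why: Standard acetal protection of the only free phenol.

Step 13
Reactants: 15 MOM coumarin; 16 phenylboronic acid
Product: 17 (S)-5-bromo-7-(methoxymethoxy)-4-phenylchroman-2-one
Conditions: Rh(acac)(C2H4)2 (3 mol %), (S)-Segphos (3.3 mol %), dioxane/H2O 10:1, 60 °C
Reagents that add atoms: none
Why: Hayashi–Miyaura asymmetric 1,4-addition in which the (S)-Segphos-bound phenylrhodium species differentiates the coumarin faces and should set C1' as S, the aryl bromide being inert to monovalent rhodium under these base-free conditions.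

Step 14
Reactants: 17 phenyl lactone
Product: 18 (3S,4S)-3-[(benzyloxy)methyl]-5-bromo-7-(methoxymethoxy)-4-phenylchroman-2-one (3,4-trans)
Conditions: LiN(SiMe3)2, THF, −78 °C; BnOCH2Cl, −78 → −40 °C
Reagents that add atoms: benzyl chloromethyl ether, ClCOCc1ccccc1
Why: Lactone enolate alkylation in which the C1' phenyl, forced pseudoaxial by the peri bromine, shields one face, so C6 should enter trans to it and set C5.

Step 15
Reactants: 18 trans lactone
Product: 19 (2S,3S)-2-[(benzyloxy)methyl]-3-[2-bromo-6-hydroxy-4-(methoxymethoxy)phenyl]-N-methoxy-N-methyl-3-phenylpropanamide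
Conditions: MeNH(OMe)·HCl, i-PrMgCl, THF, −20 → 0 °C
Reagents that add atoms: N,O-dimethylhydroxylamine hydrochloride, CNOC.Cl
Why: Weinreb aminolysis of the activated aryl lactone by the magnesium amide opens the temporary ring, frees the phenol that becomes O-5 of the target and prepares C4 for a single organometallic addition.

Step 16
Reactants: 19 phenol amide
Product: 20 (2S,3S)-2-[(benzyloxy)methyl]-3-[2-bromo-4,6-bis(methoxymethoxy)phenyl]-N-methoxy-N-methyl-3-phenylpropanamide
Conditions: MOMCl, i-Pr2NEt, CH2Cl2, 40 °C
Reagents that add atoms: chloromethyl methyl ether, COCCl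
Why: MOM protection blocks relactonisation and gives the second of the two acetal-protected phenols.

Step 17
Reactants: 11 trans cyclobutane chloride; 20 bis-MOM Weinreb amide
Product: 22 C3–C4(=O)–C5 ketone (1S,5S,9R,1'S), via alkylmagnesium chloride 21 (not isolated)
Conditions: 11, Mg (I2-activated), THF, 65 °C; then 20, THF, 0 °C → rt
Reagents that add atoms: magnesium, [Mg] (carried only by 21)
Why: Weinreb ketone synthesis forms C3–C4, the chelated tetrahedral adduct preventing over-addition, and a Grignard rather than a lithium reagent is chosen so that neither Br–metal exchange nor arene metalation competes.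

Step 18
Reactants: 22 ketone
Product: 23 C4 tertiary alcohol (1S,4S,5S,9R,1'S)
Conditions: MeMgBr (3 equiv), CH2Cl2/Et2O, −78 °C
Reagents that add atoms: methylmagnesium bromide, C[Mg]Br
Why: In this Grignard 1,2-addition the Cram-chelate model (Mg bridging C4=O and the C6 benzyloxy oxygen) and the Felkin–Anh model (C1' diarylmethyl group as the large substituent) point to the same face, so CH3 should enter anti to the C1' group and set C4 as S.

Step 19
Reactants: 23 bromo tertiary alcohol
Product: 24 chroman (1S,4S,5S,9R,1'S): C4 bears CH3 and the CH2CH2-cyclobutyl arm, C5 bears CH2OBn trans to the C1' phenyl and cis to the C4 methyl, with 5,7-bis(OMOM)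
Conditions: Pd(OAc)2 (5 mol %), 2-(di-tert-butylphosphino)-1,1'-binaphthyl (6 mol %), Cs2CO3, toluene, 80 °C
Reagents that add atoms: none
Why: Intramolecular Buchwald–Hartwig-type C–O coupling closes the six-membered pyran ring at the aryl carbon, so the C4–O bond and the C4 configuration are retained, and the tertiary alkoxide has no β-hydrogen on its carbinol carbon to eliminate.

Step 20
Reactants: 24 bis-benzyl ether
Product: 25 C6/C8 diol
Conditions: H2 (1 atm), Pd(OH)2/C, EtOAc/EtOH, rt
Reagents that add atoms: none
Why: Hydrogenolysis removes both benzyl ethers at once while no alkene is yet present, and the MOM acetals and the non-benzylic C4–O bond are inert.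

Step 21
Reactants: 25 diol
Product: 26 C6 aldehyde/C8 methyl ketone (1S,4S,5R,9R,1'S; descriptor at C5 changes by priority only)
Conditions: Dess–Martin periodinane (3 equiv), CH2Cl2, 0 °C → rt
Reagents that add atoms: none
Why: Double Dess–Martin oxidation under non-basic conditions avoids enolisation of the β-aryloxy aldehyde and erases the C8 epimer mixture.

Step 22
Reactants: 26 keto aldehyde
Product: 27 C5 vinyl chroman methyl ketone
Conditions: Ph3PCH3Br, KN(SiMe3)2, THF, 0 °C; then 26 (1.1 equiv ylide), −78 → 0 °C
Reagents that add atoms: methyltriphenylphosphonium bromide, C[P+](c1ccccc1)(c1ccccc1)c1ccccc1.[Br-]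
Why: Wittig methylenation with one equivalent of ylide at low temperature should take the aldehyde in preference to the methyl ketone and install C7 as the vinyl terminus.

Step 23
Reactants: 27 vinyl ketone
Product: 28 C8 enol triflate with C5 vinyl group (precursor of the key step)
Conditions: KN(SiMe3)2, THF, −78 °C; PhNTf2, −78 → −20 °C
Reagents that add atoms: N-phenylbis(trifluoromethanesulfonimide), O=S(=O)(N(c1ccccc1)S(=O)(=O)C(F)(F)F)C(F)(F)F
Why: Kinetic enolate triflation in which deprotonation occurs at the methyl group, because an enolate towards C9 would place an exocyclic double bond on the cyclobutane, so the methylidene is in place and C9 stays trans.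

Step 24
Reactants: 28 vinyl enol triflate
Product: 30 bis-MOM ether of the target lacking both formyl groups, via C7 B-alkyl-9-BBN adduct 29 (not isolated)
Conditions: 9-BBN dimer, THF, rt → 40 °C; then syringe-pump addition (12 h) to Pd(dppf)Cl2·CH2Cl2 (20 mol %), AsPh3 (20 mol %), Cs2CO3, DMF/THF/H2O, 50 °C, final ≤1 mM
Reagents that add atoms: 9-BBN (9-borabicyclo[3.3.1]nonane), B1C2CCCC1CCC2 (its boron unit is carried only by 29)
Why: 9-BBN places boron on C7 of the C6=C7 vinyl group, zerovalent palladium inserts into the C8–OTf bond, the hydroxo/carbonato borate of 29 hands C7 over to palladium and reductive elimination makes C7–C8. The closest known reaction type is the intramolecular B-alkyl Suzuki–Miyaura coupling of alkylboranes with alkenyl triflates or iodides, established for macrocycles and for a small number of nine-membered carbocycles. Ring B closes as a nine-membered carbocycle by sp3–sp2 coupling, with the C8=CH2 bond remaining exocyclic to the new ring. No stereocentre is created, and C1, C4, C5, C9 and C1' are spectators that carbonate cannot epimerise. The step needs hydroboration of the monosubstituted alkene only, which the bulk of 9-BBN and the geminally substituted, triflate-deactivated C8 alkene should ensure. It also needs cyclisation to outrun oligomerisation, β-hydride elimination and protodeboronation, which slow addition at high dilution, the wide-bite dppf ligand with AsPh3, and the anchoring of both arms on adjacent trans positions of the chroman and the cyclobutane should favour.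

Step 25
Reactants: 30 macrocycle
Product: 31 6,8-dibromide of 30
Conditions: NBS (2.05 equiv), MeCN, −20 → 0 °C, dark
Reagents that add atoms: N-bromosuccinimide, O=C1CCC(=O)N1Br
Why: Electrophilic aromatic bromination of the trialkoxyarene at its only two free positions should be much faster than ionic attack on the exocyclic alkene, and radical pathways are suppressed in the dark.

Step 26
Reactants: 31 dibromide
Product: 33 6,8-dialdehyde bis-MOM ether, via 6,8-dilithio arene 32 (not isolated)
Conditions: t-BuLi (4.4 equiv), THF/Et2O, −78 °C; DMF, −78 °C → rt; aq. work-up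
Reagents that add atoms: N,N-dimethylformamide, CN(C)C=O; tert-butyllithium, [Li]C(C)(C)C (lithium carried only by 32)
Why: Double bromine–lithium exchange followed by DMF formylation, each aryllithium site being stabilised by chelation to a flanking MOM oxygen.

Step 27
Reactants: 33 protected dialdehyde
Product: 34 target CNP0253700.1
Conditions: HCl (1 M in MeOH), MeOH/THF, 0 °C → rt
Reagents that add atoms: none
Why: Acetal exchange removes the MOM groups, which are especially labile ortho to formyl groups, under acid mild enough to spare the tertiary C4–O bond and the methylidene.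

## Compound list

1 | (−)-α-pinene, (1S,5S)-2,6,6-trimethylbicyclo[3.1.1]hept-2-ene | CC1=CC[C@H]2C[C@@H]1C2(C)C | starting material
2 | 2-[(1R,3R)-3-acetyl-2,2-dimethylcyclobutyl]acetic acid | OC(=O)C[C@H]1C[C@@H](C(C)=O)C1(C)C | intermediate
3 | 2-[(1R,3R)-3-acetoxy-2,2-dimethylcyclobutyl]acetic acid | OC(=O)C[C@H]1C[C@@H](OC(C)=O)C1(C)C | intermediate
4 | (1R,3S)-3-(2-hydroxyethyl)-2,2-dimethylcyclobutan-1-ol | OCC[C@H]1C[C@@H](O)C1(C)C | intermediate
5 | (1R,3R)-3-(2-chloroethyl)-2,2-dimethylcyclobutan-1-ol | ClCC[C@H]1C[C@@H](O)C1(C)C | intermediate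
6 | (R)-3-(2-chloroethyl)-2,2-dimethylcyclobutan-1-one | ClCC[C@H]1CC(=O)C1(C)C | intermediate
7 | (3S,4R)-3-(2-chloroethyl)-4-(1-hydroxyethyl)-2,2-dimethylcyclobutan-1-one | ClCC[C@H]1[C@H](C(C)O)C(=O)C1(C)C | intermediate
8 | (3S,4R)-4-[1-(benzyloxy)ethyl]-3-(2-chloroethyl)-2,2-dimethylcyclobutan-1-one | ClCC[C@H]1[C@H](C(C)OCc2ccccc2)C(=O)C1(C)C | intermediate
9 | C10 cyclobutanol from 8 | ClCC[C@H]1[C@H](C(C)OCc2ccccc2)C(O)C1(C)C | intermediate
10 | imidazole-1-carbothioate of 9 | ClCC[C@H]1[C@H](C(C)OCc2ccccc2)C(OC(=S)n2ccnc2)C1(C)C | intermediate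
11 | [(1-{(1R,2S)-2-(2-chloroethyl)-3,3-dimethylcyclobutyl}ethoxy)methyl]benzene | ClCC[C@H]1[C@H](C(C)OCc2ccccc2)CC1(C)C | intermediate
12 | 5-bromoresorcinol | Oc1cc(O)cc(Br)c1 | starting material
13 | ethyl propiolate | C#CC(=O)OCC | starting material
14 | 5-bromo-7-hydroxycoumarin | O=C1C=Cc2c(Br)cc(O)cc2O1 | intermediate
15 | 5-bromo-7-(methoxymethoxy)coumarin | O=C1C=Cc2c(Br)cc(OCOC)cc2O1 | intermediate
16 | phenylboronic acid | OB(O)c1ccccc1 | starting material
17 | (S)-5-bromo-7-(methoxymethoxy)-4-phenylchroman-2-one | O=C1C[C@@H](c2ccccc2)c2c(Br)cc(OCOC)cc2O1 | intermediate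
18 | (3S,4S)-3-[(benzyloxy)methyl]-5-bromo-7-(methoxymethoxy)-4-phenylchroman-2-one | c1ccccc1COC[C@@H]2[C@@H](c3ccccc3)c3c(Br)cc(OCOC)cc3OC2=O | intermediate
19 | Weinreb amide with free phenol (2S,3S) | c1ccccc1COC[C@@H](C(=O)N(C)OC)[C@@H](c3ccccc3)c3c(Br)cc(OCOC)cc3O | intermediate
20 | bis-MOM Weinreb amide (2S,3S) | c1ccccc1COC[C@@H](C(=O)N(C)OC)[C@@H](c3ccccc3)c3c(Br)cc(OCOC)cc3OCOC | intermediate
21 | alkylmagnesium chloride from 11 | Cl[Mg]CC[C@H]1[C@H](C(C)OCc2ccccc2)CC1(C)C | intermediate
22 | C4 ketone (1S,5S,9R,1'S) | c1ccccc1COC[C@@H](C(=O)CC[C@H]4[C@H](C(C)OCc5ccccc5)CC4(C)C)[C@@H](c3ccccc3)c3c(Br)cc(OCOC)cc3OCOC | intermediate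
23 | C4 tertiary alcohol (1S,4S,5S,9R,1'S) | c1ccccc1COC[C@@H]([C@](O)(C)CC[C@H]4[C@H](C(C)OCc5ccccc5)CC4(C)C)[C@@H](c3ccccc3)c3c(Br)cc(OCOC)cc3OCOC | intermediate
24 | chroman bis-benzyl ether (1S,4S,5S,9R,1'S) | c1ccccc1COC[C@@H]2[C@@H](c3ccccc3)c3c(OCOC)cc(OCOC)cc3O[C@@]2(C)CC[C@H]4[C@H](C(C)OCc5ccccc5)CC4(C)C | intermediate
25 | chroman C6/C8 diol | OC[C@@H]2[C@@H](c3ccccc3)c3c(OCOC)cc(OCOC)cc3O[C@@]2(C)CC[C@H]4[C@H](C(C)O)CC4(C)C | intermediate
26 | chroman C6 aldehyde/C8 methyl ketone | O=C[C@@H]2[C@@H](c3ccccc3)c3c(OCOC)cc(OCOC)cc3O[C@@]2(C)CC[C@H]4[C@H](C(C)=O)CC4(C)C | intermediate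
27 | C5 vinyl chroman methyl ketone (1S,4S,5R,9R,1'S) | C=C[C@@H]2[C@@H](c3ccccc3)c3c(OCOC)cc(OCOC)cc3O[C@@]2(C)CC[C@H]4[C@H](C(C)=O)CC4(C)C | intermediate
28 | C5 vinyl chroman C8 enol triflate | C=C[C@@H]2[C@@H](c3ccccc3)c3c(OCOC)cc(OCOC)cc3O[C@@]2(C)CC[C@H]2[C@H](C(OS(=O)(=O)C(F)(F)F)=C)CC2(C)C | intermediate
29 | C7 B-alkyl-9-BBN adduct of 28 | B1(C2CCCC1CCC2)CC[C@@H]3[C@@H](c4ccccc4)c4c(OCOC)cc(OCOC)cc4O[C@@]3(C)CC[C@H]5[C@H](C(OS(=O)(=O)C(F)(F)F)=C)CC5(C)C | intermediate
30 | bis-MOM ether of the target lacking the formyl groups | C=C1CC[C@@H]2[C@@H](c3ccccc3)c3c(OCOC)cc(OCOC)cc3O[C@@]2(C)CC[C@H]2[C@H]1CC2(C)C | intermediate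
31 | 6,8-dibromide of 30 | C=C1CC[C@@H]2[C@@H](c3ccccc3)c3c(OCOC)c(Br)c(OCOC)c(Br)c3O[C@@]2(C)CC[C@H]2[C@H]1CC2(C)C | intermediate
32 | 6,8-dilithio arene | C=C1CC[C@@H]2[C@@H](c3ccccc3)c3c(OCOC)c([Li])c(OCOC)c([Li])c3O[C@@]2(C)CC[C@H]2[C@H]1CC2(C)C | intermediate
33 | 6,8-dialdehyde bis-MOM ether | C=C1CC[C@@H]2[C@@H](c3ccccc3)c3c(OCOC)c(C=O)c(OCOC)c(C=O)c3O[C@@]2(C)CC[C@H]2[C@H]1CC2(C)C | intermediate
34 | CNP0253700.1 (1S,4S,5R,9R,1'S) | C=C1CC[C@@H]2[C@@H](c3ccccc3)c3c(O)c(C=O)c(O)c(C=O)c3O[C@@]2(C)CC[C@H]2[C@H]1CC2(C)C | target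

## Step count and risks

Total steps: 27. Longest linear sequence: 21 (steps 1–10 and 17–27).

**Step 24 (ring B closure).**
- Intermolecular coupling to oligomers, protodeboronation or β-hydride elimination of the alkylpalladium species may win before the strained nine-membered transition state is reached.
- The fallback makes the same C7–C8 bond by carbonyl addition.
- It sets out from 28. 9-BBN followed by NaBO3·4H2O gives the C7 primary alcohol F1, and Dess–Martin oxidation gives the C7 aldehyde F2.
- CrCl2 with catalytic NiCl2 in DMSO/THF at high dilution (Nozaki–Hiyama–Kishi reaction of the enol triflate with the aldehyde) closes ring B to the C7 allylic alcohol F3.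
- ClCO2Me/pyridine then gives the allylic methyl carbonate F4.
- Pd(OAc)2/n-Bu3P/HCO2NH4 (Tsuji formate reduction, hydride delivered to the more substituted allyl terminus C7, so the methylidene is kept) comes back to the route at 30.

**Step 19 (pyran closure).**
- C–O reductive elimination from the crowded arylpalladium alkoxide may be slow. Hydrodebromination or C–H palladation of the neighbouring C1' phenyl ring could then take over.
- The fallback is a metal-free elimination–addition that sets out from 23, using LiN(i-Pr)2 (3 equiv) in THF, −78 °C → rt.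
- The base deprotonates the alcohol and the arene C–H between Br and OMOM, and loss of bromide gives the aryne lithium alkoxide F5.
- The tethered alkoxide adds to the aryne carbon remote from OMOM (the position favoured by the inductive effect of that group, and the one that gives the six-membered ring).
- Protonation on work-up comes back to the route at 24.

**Step 26 (double formylation).**
- The second bromine–lithium exchange may stay incomplete, or the dilithio arene may pick up a proton. Either would leave mono-aldehyde or debrominated material.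
- The fallback formylates the free phenol electrophilically instead of through organolithium species, and sets out from 30 (steps 25–27 are bypassed).
- HCl in MeOH gives the 5,7-dihydroxychroman macrocycle F6.
- Excess POCl3/DMF (Vilsmeier–Haack formylation, MeCN, 0 °C → rt, then aqueous NaOAc hydrolysis) attacks both free positions 6 and 8 and comes back to the route at 34.

Further compounds
F1 | step 24 | C7 primary alcohol of the enol triflate | OCC[C@@H]2[C@@H](c3ccccc3)c3c(OCOC)cc(OCOC)cc3O[C@@]2(C)CC[C@H]4[C@H](C(OS(=O)(=O)C(F)(F)F)=C)CC4(C)C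
F2 | step 24 | C7 aldehyde of the enol triflate | O=CC[C@@H]2[C@@H](c3ccccc3)c3c(OCOC)cc(OCOC)cc3O[C@@]2(C)CC[C@H]4[C@H](C(OS(=O)(=O)C(F)(F)F)=C)CC4(C)C
F3 | step 24 | ring B C7 allylic alcohol (C7 epimers) | C=C1C(O)C[C@@H]2[C@@H](c3ccccc3)c3c(OCOC)cc(OCOC)cc3O[C@@]2(C)CC[C@H]2[C@H]1CC2(C)C
F4 | step 24 | C7 allylic methyl carbonate | C=C1C(OC(=O)OC)C[C@@H]2[C@@H](c3ccccc3)c3c(OCOC)cc(OCOC)cc3O[C@@]2(C)CC[C@H]2[C@H]1CC2(C)C
F5 | step 19 | aryne lithium alkoxide from 23 | c1ccccc1COC[C@@H]([C@](O[Li])(C)CC[C@H]4[C@H](C(C)OCc5ccccc5)CC4(C)C)[C@@H](c3ccccc3)C3=C(OCOC)C=C(OCOC)C#C3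
F6 | step 26 | 5,7-dihydroxychroman macrocycle | C=C1CC[C@@H]2[C@@H](c3ccccc3)c3c(O)cc(O)cc3O[C@@]2(C)CC[C@H]2[C@H]1CC2(C)C
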